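**Assumption (one line):** (+)-(2R,3R)-dihydromorin, a natural flavanonol commercially available from Morus/Maclura heartwood, is the chiral starting material. Its C2 carries the same spatial arrangement as C2 of the (2S)-target, and C2 survives the mild steps below with no erosion.

## Retrosynthesis
- The target comes from removing two MOM groups from a C6-prenyl, 4',5'-chromene flavanone (**15**).
- The C6 prenyl comes from allyl→prenyl cross-metathesis. The allyl group and the dimethylchromene ring form together in one thermal step: a 5-O-allyl aromatic Claisen and a 4'-O-(1,1-dimethylpropargyl) Claisen/[1,5]-H/oxa-6π-electrocyclization cascade.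
- Those ethers come from sequential O-alkylations of (2S)-5,7,2',4'-tetrahydroxyflavanone in the order of phenol acidity (7 > 4' > 2' >> 5, with 5-OH chelated).
- That flavanone comes from SmI2 removal of the C3-OAc of peracetylated dihydromorin. Ring order: rings A, B and C are inherited intact; the pyran ring forms last, in the electrocyclization.

## Route

**Step 1**
Reactants: **1** (+)-dihydromorin; **2** acetic anhydride
Product: **3** pentaacetate of dihydromorin
Conditions: Ac2O (8 equiv), pyridine, DMAP (cat.), rt, 12 h
Reagents that add atoms: acetic anhydride, CC(=O)OC(C)=O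
Why: Exhaustive O-acetylation masks the four phenols, so the only α-acyloxy ketone left is 3-OAc for the SmI2 step. Acylation is mild and leaves C2 untouched.

**Step 2**
Reactant: **3**
Product: **4** (2S)-5,7,2',4'-tetraacetoxyflavanone
Conditions: SmI2 (2.5 equiv), THF/MeOH, –78 °C
Reagents that add atoms: none
Why: Single-electron reductive cleavage of the α-acyloxy ketone (SmI2 deoxygenation) gives a Sm enolate that MeOH protonates at once. This removes the C3 stereocenter and leaves C2, which is set by the chiral pool, intact. The aryl acetates survive.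

**Step 3**
Reactant: **4**
Product: **5** (2S)-5,7,2',4'-tetrahydroxyflavanone (steppogenin)
Conditions: AcCl (0.2 equiv), MeOH, reflux
Reagents that add atoms: none
Why: Acid-catalysed methanolysis removes the aryl acetates (as MeOAc) without base, which avoids retro-oxa-Michael racemization of the flavanone.

**Step 4**
Reactants: **5**; **6** chloromethyl methyl ether
Product: **7** 7-O-MOM ether of **5**
Conditions: MOMCl (1.05 equiv), K2CO3, acetone, 0 °C→rt
Reagents that add atoms: MOMCl, COCCl
Why: 7-OH is by far the most acidic phenol (conjugated to C4=O), so it alkylates selectively; 5-OH is chelated and stays free. This is a Williamson-type O-alkylation, and C2 is untouched.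

**Step 5**
Reactants: **7**; **8** 3-chloro-3-methylbut-1-yne
Product: **9** 4'-O-(1,1-dimethylprop-2-ynyl) ether
Conditions: **8** (1.5 equiv), K2CO3, KI, CuI (cat.), acetone, 45 °C
Reagents that add atoms: 3-chloro-3-methylbut-1-yne, C#CC(C)(C)Cl
Why: Cu(I)-assisted O-propargylation. The more acidic and less hindered 4'-OH reacts in preference to the hindered 2'-OH, and the chelated 5-OH does not react.

**Step 6**
Reactants: **9**; **6** MOMCl
Product: **10** 2'-O-MOM ether of **9**
Conditions: MOMCl (1.5 equiv), K2CO3, DMF, rt
Reagents that add atoms: MOMCl, COCCl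
Why: Protecting 2'-OH prevents it from being allylated in the next step, which would lead to a wrong B-ring Claisen.

**Step 7**
Reactants: **10**; **11** allyl bromide
Product: **12** 5-O-allyl ether
Conditions: allyl bromide (3 equiv), K2CO3, DMF, 60 °C
Reagents that add atoms: allyl bromide, C=CCBr
Why: 5-OH is the only free OH left, and warm DMF/K2CO3 alkylates the chelated phenol. The MOM ethers and the tertiary propargyl ether are inert.

**Step 8** (key step)
Reactant: **12**
Product: **13** 6-allyl-5-hydroxy flavanone with the 2,2-dimethylchromene on B ring (bis-MOM)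
Conditions: o-dichlorobenzene, BHT, 185 °C, sealed tube, 10 h
Reagents that add atoms: none
Why: Two pericyclic processes run in one pot.
- The 5-O-allyl aromatic Claisen [3,3] shift can only go to C6, because C4a is blocked, and it regenerates the chelated 5-OH.
- The 4'-O-propargyl ether undergoes Claisen [3,3], then a [1,5]-H shift, then oxa-6π-electrocyclization to the 2,2-dimethyl-2H-chromene. The meta 2'-OMOM directs the [3,3] shift to C5', the position para to it.
- No new stereocenter forms, and C2 is untouched.

**Step 9**
Reactants: **13**; **14** 2-methylbut-2-ene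
Product: **15** 6-prenyl bis-MOM flavanone
Conditions: Hoveyda–Grubbs II (10 mol%), **14** (30 equiv), CH2Cl2, 40 °C, 12 h
Reagents that add atoms: 2-methylbut-2-ene, CC=C(C)C
Why: Olefin cross-metathesis converts the terminal allyl group into the prenyl group and releases propene. The hindered, styrenyl chromene alkene is far less reactive than the monosubstituted allyl alkene.

**Step 10**
Reactant: **15**
Product: **16** target
Conditions: 3 M HCl, THF/MeOH (1:1), 35 °C, 3 h
Reagents that add atoms: none
Why: Acidolysis of the two aryl MOM acetals frees 7-OH and 2'-OH. The prenyl group, chromene and flavanone ring tolerate brief dilute acid, and C2 is not involved.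

## Compound list
1 | (+)-dihydromorin, (2R,3R)-3,5,7,2',4'-pentahydroxyflavanone | Oc1cc2c(c(O)c1)C(=O)[C@H](O)[C@@H](c1ccc(O)cc1O)O2 | starting material
2 | acetic anhydride | CC(=O)OC(C)=O | starting material (reagent)
3 | dihydromorin pentaacetate | CC(=O)Oc1cc2c(c(OC(C)=O)c1)C(=O)[C@H](OC(C)=O)[C@@H](c1ccc(OC(C)=O)cc1OC(C)=O)O2 | intermediate
4 | (2S)-5,7,2',4'-tetraacetoxyflavanone | CC(=O)Oc1cc2c(c(OC(C)=O)c1)C(=O)C[C@@H](c1ccc(OC(C)=O)cc1OC(C)=O)O2 | intermediate
5 | (2S)-5,7,2',4'-tetrahydroxyflavanone (steppogenin) | Oc1cc2c(c(O)c1)C(=O)C[C@@H](c1ccc(O)cc1O)O2 | intermediate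
6 | chloromethyl methyl ether | COCCl | starting material (reagent)
7 | 7-O-MOM-steppogenin | COCOc1cc2c(c(O)c1)C(=O)C[C@@H](c1ccc(O)cc1O)O2 | intermediate
8 | 3-chloro-3-methylbut-1-yne | C#CC(C)(C)Cl | starting material (reagent)
9 | 7-O-MOM-4'-O-(1,1-dimethylpropargyl) flavanone | COCOc1cc2c(c(O)c1)C(=O)C[C@@H](c1ccc(OC(C)(C)C#C)cc1O)O2 | intermediate
10 | 7,2'-di-O-MOM-4'-O-(1,1-dimethylpropargyl) flavanone | COCOc1cc2c(c(O)c1)C(=O)C[C@@H](c1ccc(OC(C)(C)C#C)cc1OCOC)O2 | intermediate
11 | allyl bromide | C=CCBr | starting material (reagent)
12 | 5-O-allyl analogue of 10 | COCOc1cc2c(c(OCC=C)c1)C(=O)C[C@@H](c1ccc(OC(C)(C)C#C)cc1OCOC)O2 | intermediate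
13 | 6-allyl-5-hydroxy-7,2'-di-O-MOM flavanone with 4',5'-dimethylchromene | C=CCc1c(OCOC)cc2c(c1O)C(=O)C[C@@H](c1cc3c(cc1OCOC)OC(C)(C)C=C3)O2 | intermediate
14 | 2-methylbut-2-ene | CC=C(C)C | starting material (reagent)
15 | 6-prenyl-7,2'-di-O-MOM flavanone with 4',5'-dimethylchromene | CC(C)=CCc1c(OCOC)cc2c(c1O)C(=O)C[C@@H](c1cc3c(cc1OCOC)OC(C)(C)C=C3)O2 | intermediate
16 | target, (2S) | CC(C)=CCc1c(O)cc2c(c1O)C(=O)C[C@@H](c1cc3c(cc1O)OC(C)(C)C=C3)O2 | target

**Total steps:** 10. **Longest linear sequence:** 10.

## Three steps most likely to fail
1. **Step 2 (SmI2 deoxygenation):** The Sm enolate carries a β-aryloxy leaving group, so ring-opening to the chalcone and racemization is possible.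
   Fallback: a radical route with no enolate. Protect the phenols of **1** as MOM ethers under K2CO3 (3-OH stays free), convert 3-OH to its imidazolyl thiocarbonate, and deoxygenate with Bu3SnH/AIBN.
2. **Step 8 (double thermal rearrangement):** 185 °C risks erosion of C2 configuration and poor chemoselectivity between the two rearrangements.
   Fallback: drop the thermal cascade. Close the chromene at room temperature by Au(I)-catalysed 6-endo hydroarylation of the 4'-propargyl ether. Install the C6 prenyl in a separate, lower-temperature sequence.
3. **Step 9 (allyl→prenyl cross-metathesis):** Yields are modest with a free chelated phenol, and the chromene alkene may interfere.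
   Fallback: avoid the cross-metathesis. Make the 5-O-(1,1-dimethylpropargyl) ether in Step 7, Lindlar-reduce it to the 1,1-dimethylallyl ether, and let the Claisen rearrangement deliver the normal prenyl group directly.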